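| flask | Q | X | E | remark | time |
|---|---|---|---|---|---|
| Tuesday's | 0.10 M | 0.10 M (fed, over 5.0 d) | 1.4 µM | run made earlier |  |
| flask | 0.10 M | 0.100 M (fed, over 5.0 d) | 0.72 µM |  | 15 d |

Tuesday's run (percent of the Q charged)

| time / h | L / % | Q / % |
|---|---|---|
| 2.50 | 4.0 | 96.4 |
| 8.00 | 12.2 | 87.6 |
| 12.0 | 18.0 | 82.8 |
| 20.0 | 27.9 | 71.9 |
| 30.0 | 39.5 | 60.1 |
| 40.0 | 48.9 | 50.2 |

(readings scatter by 0.5 percentage points)

- when, up to 15 d, the flask holds most L
- the amount of L, in percent of the Q charged, at that time

- no earlier run changes the charge of E; that part of a forecast is a guess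

1. Start from the slowness of Tuesday's run: after 40.0 h it holds 48.9 % L, and read as first order that is a gain rate kg of 0.0168 /h.

2. At that reading, L and Q fall short of the charge by 0.9 percentage points, against a scatter of 0.5 points, so this is a weak reading. Take it as a first-order loss of L. The L present over that time sums to 10.9 h of whole charge, so the loss rate kl is 8.28 × 10⁻⁴ /h.

3. Gain over loss is 20.3; call this ratio ρ, the selectivity factor.

4. [L] peaks at the crossing where kg[Q] equals kl[L]. For two first-order steps in a row, ρ puts it at kg·t = 3.17, with a height of 85.5 % of the Q charged.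

5. No run varies E, so guess that both rates follow [E]. Then ρ holds, and the new flask has kg = 0.207 /d, which gives a crossing at 15.3 d, about the 15 d allowed.

6. The forecast, citing “a slow loss of L”, says 12 d and 78 %, earlier and lower than this reckoning.

7. The new flask peaks at 11.3 d with 82.6 %, earlier than the crossing reckoned, and by then it holds 11.0 % J.

    Z ⇌ E + L (K = 0.0432 M, k = 1130 /h)
    X + E ⇌ G (K = 560 /M, k = 1.21 × 10⁶ /M/h)
    Q + E ⇌ Z (K = 822 /M, k = 8.24 × 10⁵ /M/h)
    G → E + D (k = 941 /h)
    L + E ⇌ J + E, rate k5*[E]*[L] forward; the back reaction follows from the equilibrium constant (K = 0.624, k = 27100 /M/h)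

8. Take the neighbour flask with 4.3 × 10⁻⁷ M of E. There ρ gives kg = 0.124 /d and a crossing at 25.6 d, later than the limit, with 79.6 % L at the limit. Its best is 75.7 %, and at 15.0 d it holds 75.7 % L.

All runs stem from a simulated flask from invented constants.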